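## Retrosynthetic overview

1. The target comes from keto diol 20 by double acetylation; the β,γ-unsaturated ketone comes from methyl ester 16 via its Weinreb amide and a 2-isopropylallyl anion made from 2,3-dimethylbut-1-ene.
2. Key bond: the CH2–CH2 bond between the oxepane side arm and the CH2 next to the CH(CH3)C=O carbon. It is made late by sp3–sp3 Negishi coupling of a zinc ester homoenolate (14, from chiral-pool bromo ester 13) with primary bromide 12, which joins two carbons that are each β to an oxygenated carbon.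
3. The oxepane (the only ring) is closed in step 6 by 7-endo attack of the primary hydroxyl on the tertiary carbon of (R,R)-epoxide 9, with inversion; the epoxide comes from Shi epoxidation of E-alkene 8.
4. Compound 8 comes from a B-alkyl Suzuki coupling of bromodiene 4 with Z-iodoenoate 6, which fixes the exocyclic alkene geometry.
5. Diene 4 comes from but-3-yn-1-ol by carboalumination/vinylation; iodoenoate 6 comes from methyl 4-hydroxybut-2-ynoate.

Assumption: methyl 4-hydroxybut-2-ynoate (5), methyl (2S)-3-bromo-2-methylpropanoate (13) and the D-fructose-derived Shi ketone are bought as such.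

## Route

Step 1
Reactants: 1 but-3-yn-1-ol
Product: 3 (3E)-3-methylhexa-3,5-dien-1-ol, via alkenylalane 2 (not isolated)
Conditions: Me3Al (3 equiv), Cp2ZrCl2 (25 mol%), CH2Cl2, 0 → 23 °C; then CH2=CHBr, Pd(PPh3)4 (5 mol%), ZnCl2 (cat.), THF, 23 °C; aq. HCl, 0 °C
Reagents that add atoms: trimethylaluminium C[Al](C)C; bromoethene C=CBr
Why: Negishi Zr-catalysed carboalumination adds Me and Al syn across the terminal alkyne, and the Pd/Zn-cocatalysed Negishi coupling of the alkenylalane with vinyl bromide keeps that E geometry.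

Step 2
Reactants: 3 (3E)-3-methylhexa-3,5-dien-1-ol
Product: 4 (3E)-6-bromo-4-methylhexa-1,3-diene
Conditions: CBr4, PPh3, CH2Cl2, 0 °C
Reagents that add atoms: carbon tetrabromide BrC(Br)(Br)Br
Why: Appel bromination of the primary alcohol is neutral and leaves the diene untouched.

Step 3
Reactants: 5 methyl 4-hydroxybut-2-ynoate
Product: 6 methyl (2Z)-4-hydroxy-3-iodobut-2-enoate
Conditions: NaI, AcOH, 70 °C
Reagents that add atoms: sodium iodide [Na+].[I-]
Why: Anti hydroiodination of the ynoate (conjugate addition of iodide, then protonation) gives the Z-β-iodoenoate, so the hydroxymethyl group is trans to the ester and cannot lactonise.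

Step 4
Reactants: 4 (3E)-6-bromo-4-methylhexa-1,3-diene; 6 methyl (2Z)-4-hydroxy-3-iodobut-2-enoate
Product: 8 methyl (2E,6E)-9-bromo-3-(hydroxymethyl)-7-methylnona-2,6-dienoate, via B-alkyl-9-BBN 7 (not isolated)
Conditions: 9-BBN-H, THF, 0 → 23 °C; then 6, PdCl2(dppf) (5 mol%), AsPh3, Cs2CO3, DMF–H2O, 23 °C
Reagents that add atoms: none
Why: 9-BBN hydroborates only the terminal CH2= of the 1,3-diene, and the B-alkyl Suzuki–Miyaura coupling replaces iodide with retention, which sets the alkene geometry that becomes the exocyclic olefin.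

Step 5
Reactants: 8 methyl (2E,6E)-9-bromo-3-(hydroxymethyl)-7-methylnona-2,6-dienoate
Product: 9 methyl (2E)-5-[(2R,3R)-3-(2-bromoethyl)-3-methyloxiran-2-yl]-3-(hydroxymethyl)pent-2-enoate
Conditions: Shi ketone (D-fructose-derived, 30 mol%), Oxone, K2CO3, n-Bu4NHSO4, MeCN–DMM–aq. borate buffer (pH 10.5), 0 °C
Reagents that add atoms: potassium peroxymonosulfate (Oxone) [K+].[O-]S(=O)(=O)OO
Why: Shi asymmetric epoxidation attacks only the electron-rich trialkyl alkene (the enoate is inert), and the D-fructose-derived dioxirane sets both epoxide stereocentres as R,R.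

Step 6
Reactants: 9 methyl (2E)-5-[(2R,3R)-3-(2-bromoethyl)-3-methyloxiran-2-yl]-3-(hydroxymethyl)pent-2-enoate
Product: 11 methyl (2E)-2-[(6R,7S)-7-(2-bromoethyl)-7-methyl-6-(trimethylsilyloxy)oxepan-3-ylidene]acetate, via hydroxy oxepane 10 (not isolated)
Conditions: CSA (5 mol%), HFIP–CH2Cl2, 0 °C; evaporate; TMSCl, Et3N, DMAP (cat.), CH2Cl2, 0 °C
Reagents that add atoms: chlorotrimethylsilane C[Si](C)(C)Cl
Why: In this acid-promoted 7-endo epoxy-alcohol cyclisation the ionising medium puts the positive charge on the tertiary epoxide carbon, which the primary hydroxyl attacks with inversion to set the quaternary S centre while the carbinol carbon stays R, and silylation in the same flask keeps the new hydroxyl from closing onto the bromide.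

Step 7
Reactants: 11 methyl (2E)-2-[(6R,7S)-7-(2-bromoethyl)-7-methyl-6-(trimethylsilyloxy)oxepan-3-ylidene]acetate
Product: 12 (2E)-2-[(6R,7S)-7-(2-bromoethyl)-7-methyl-6-(trimethylsilyloxy)oxepan-3-ylidene]ethan-1-ol
Conditions: DIBAL-H (2.5 equiv), CH2Cl2, −78 °C; Rochelle salt
Reagents that add atoms: none
Why: DIBAL-H 1,2-reduction takes the conjugated ester to the allylic alcohol, while the alkyl bromide and the silyl ether are inert at −78 °C.

Step 8 (key step)
Reactants: 12 (2E)-2-[(6R,7S)-7-(2-bromoethyl)-7-methyl-6-(trimethylsilyloxy)oxepan-3-ylidene]ethan-1-ol; 13 methyl (2S)-3-bromo-2-methylpropanoate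
Product: 16 methyl (2R)-5-[(2S,3R,6E)-3-hydroxy-6-(2-hydroxyethylidene)-2-methyloxepan-2-yl]-2-methylpentanoate, via zinc homoenolate 14 (not isolated), via silyl ether 15 (not isolated)
Conditions: 13 (2.5 equiv), Zn dust (I2-activated), DMA, 40 °C; then 12, Ni(cod)2 (8 mol%), s-Bu-Pybox (16 mol%), DMA, 23 °C; aq. citric acid–MeOH work-up
Reagents that add atoms: none
Why: Fu-type Ni/Pybox alkyl–alkyl Negishi coupling joins the zinc ester homoenolate (a β-carbanion of the ester) to the unactivated primary bromide, the α-methyl stereocentre is carried unchanged from 13, and the mild acid work-up removes the TMS group.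

Step 9
Reactants: 16 methyl (2R)-5-[(2S,3R,6E)-3-hydroxy-6-(2-hydroxyethylidene)-2-methyloxepan-2-yl]-2-methylpentanoate; 17 2,3-dimethylbut-1-ene
Product: 20 (4R)-1-[(2S,3R,6E)-3-hydroxy-6-(2-hydroxyethylidene)-2-methyloxepan-2-yl]-4,8-dimethyl-7-methylidenenonan-5-one, via Weinreb amide 18 (not isolated), via allyllithium 19 (not isolated)
Conditions: MeNH(OMe)·HCl (3 equiv), i-PrMgCl (7.8 equiv), THF, −20 → 0 °C; then 19 [from 17 (excess), n-BuLi, TMEDA, hexane, 23 °C], −78 °C; cold aq. NH4Cl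
Reagents that add atoms: none
Why: In this Weinreb ketone synthesis the ester is converted to the amide by ClMgN(OMe)Me and the allyllithium (from allylic metalation of 17 at its methyl group) adds once, because the chelated tetrahedral intermediate releases the β,γ-unsaturated ketone only on cold quench, which avoids over-addition, double-bond migration and epimerisation.

Step 10
Reactants: 20 (4R)-1-[(2S,3R,6E)-3-hydroxy-6-(2-hydroxyethylidene)-2-methyloxepan-2-yl]-4,8-dimethyl-7-methylidenenonan-5-one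
Product: 21 (2E)-2-[(6R,7S)-6-acetoxy-7-[(4R)-4,8-dimethyl-7-methylidene-5-oxononyl]-7-methyloxepan-3-ylidene]ethyl acetate
Conditions: Ac2O, pyridine, DMAP (cat.), CH2Cl2, 0 → 23 °C
Reagents that add atoms: acetic anhydride CC(=O)OC(C)=O
Why: DMAP-catalysed acetylation esterifies the primary allylic and the secondary alcohol under mild base that neither moves the β,γ-double bond nor epimerises the α-methyl ketone.

## Compound list

1 | but-3-yn-1-ol | C#CCCO | starting material
2 | dimethylaluminium (3E)-4-(dimethylalumanyl)-3-methylbut-3-en-1-olate | C[Al](C)OCC/C(C)=C/[Al](C)C | intermediate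
3 | (3E)-3-methylhexa-3,5-dien-1-ol | OCC/C(C)=C/C=C | intermediate
4 | (3E)-6-bromo-4-methylhexa-1,3-diene | BrCC/C(C)=C/C=C | intermediate
5 | methyl 4-hydroxybut-2-ynoate | COC(=O)C#CCO | starting material
6 | methyl (2Z)-4-hydroxy-3-iodobut-2-enoate | COC(=O)/C=C(\I)CO | intermediate
7 | 9-[(3E)-6-bromo-4-methylhex-3-en-1-yl]-9-borabicyclo[3.3.1]nonane | BrCC/C(C)=C/CCB1C2CCCC1CCC2 | intermediate
8 | methyl (2E,6E)-9-bromo-3-(hydroxymethyl)-7-methylnona-2,6-dienoate | COC(=O)/C=C(\CC/C=C(\C)CCBr)CO | intermediate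
9 | methyl (2E)-5-[(2R,3R)-3-(2-bromoethyl)-3-methyloxiran-2-yl]-3-(hydroxymethyl)pent-2-enoate | COC(=O)/C=C(\CC[C@H]1O[C@]1(C)CCBr)CO | intermediate
10 | methyl (2E)-2-[(6R,7S)-7-(2-bromoethyl)-6-hydroxy-7-methyloxepan-3-ylidene]acetate | BrCC[C@]1(C)OC/C(=C/C(=O)OC)CC[C@H]1O | intermediate
11 | methyl (2E)-2-[(6R,7S)-7-(2-bromoethyl)-7-methyl-6-(trimethylsilyloxy)oxepan-3-ylidene]acetate | BrCC[C@]1(C)OC/C(=C/C(=O)OC)CC[C@H]1O[Si](C)(C)C | intermediate
12 | (2E)-2-[(6R,7S)-7-(2-bromoethyl)-7-methyl-6-(trimethylsilyloxy)oxepan-3-ylidene]ethan-1-ol | BrCC[C@]1(C)OC/C(=C/CO)CC[C@H]1O[Si](C)(C)C | intermediate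
13 | methyl (2S)-3-bromo-2-methylpropanoate | C[C@H](CBr)C(=O)OC | starting material
14 | bromo[(2S)-3-methoxy-2-methyl-3-oxopropyl]zinc | C[C@H](C[Zn]Br)C(=O)OC | intermediate
15 | methyl (2R)-5-[(2S,3R,6E)-6-(2-hydroxyethylidene)-2-methyl-3-(trimethylsilyloxy)oxepan-2-yl]-2-methylpentanoate | COC(=O)[C@H](C)CCC[C@]1(C)OC/C(=C/CO)CC[C@H]1O[Si](C)(C)C | intermediate
16 | methyl (2R)-5-[(2S,3R,6E)-3-hydroxy-6-(2-hydroxyethylidene)-2-methyloxepan-2-yl]-2-methylpentanoate | COC(=O)[C@H](C)CCC[C@]1(C)OC/C(=C/CO)CC[C@H]1O | intermediate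
17 | 2,3-dimethylbut-1-ene | C=C(C)C(C)C | starting material
18 | (2R)-5-[(2S,3R,6E)-3-hydroxy-6-(2-hydroxyethylidene)-2-methyloxepan-2-yl]-N-methoxy-N,2-dimethylpentanamide | CON(C)C(=O)[C@H](C)CCC[C@]1(C)OC/C(=C/CO)CC[C@H]1O | intermediate
19 | (3-methyl-2-methylidenebutyl)lithium | [Li]CC(=C)C(C)C | intermediate
20 | (4R)-1-[(2S,3R,6E)-3-hydroxy-6-(2-hydroxyethylidene)-2-methyloxepan-2-yl]-4,8-dimethyl-7-methylidenenonan-5-one | C=C(CC(=O)[C@H](C)CCC[C@]1(C)OC/C(=C/CO)CC[C@H]1O)C(C)C | intermediate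
21 | (2E)-2-[(6R,7S)-6-acetoxy-7-[(4R)-4,8-dimethyl-7-methylidene-5-oxononyl]-7-methyloxepan-3-ylidene]ethyl acetate | C=C(CC(=O)[C@H](C)CCC[C@]1(C)OC/C(=C/COC(C)=O)CC[C@H]1OC(C)=O)C(C)C | target

## Step count and risks

Total steps: 10. Longest linear sequence: 9 steps (1 → 3 → 4 → 8 → 9 → 11 → 12 → 16 → 20 → 21).

**Step 6 (oxepane closure).** The 6-exo attack on the secondary epoxide carbon would give a tetrahydropyran instead of the oxepane. The fallback sets out from epoxide 9 and comes back at silyl ether 11.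
- Displace the bromide of 9 with 2-nitrophenylselenide anion [(2-O2NC6H4Se)2, NaBH4, EtOH, 0 °C] to give the selenide epoxide F1.
- Oxidise with H2O2/pyridine; the selenoxide eliminates to the vinyl epoxide F2, in which the tertiary epoxide carbon is now also allylic.
- Treat with CSA in CH2Cl2 (−40 → 0 °C); the π-activated endo opening gives the vinyl oxepane F3.
- Silylate (TMSCl, Et3N) to the silyl ether F4.
- Hydroborate the vinyl group with 9-BBN to the alkylborane F5, then brominate the primary B–C bond (Br2, NaOMe, 0 °C) to reach 11.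

**Step 8 (key coupling).** Zinc ester homoenolates transmetalate slowly because of internal chelation, the alkyl–nickel species can lose β-hydride to give methacrylate, and the substrate carries a free allylic alcohol. The fallback sets out from bromide 12 and comes back at silyl ether 15, which the same acidic work-up turns into 16.
- Convert 12 with 2-nitrophenylselenide anion to the aryl selenide F6.
- Oxidise and eliminate (H2O2, pyridine) to the vinyl oxepane F7.
- Join F7 by olefin cross-metathesis (Hoveyda–Grubbs II, CH2Cl2, 40 °C) to methyl (2R)-2-methylpent-4-enoate (made from the purchasable acid), giving the E-alkene F8.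
- Hydrogenate only the new disubstituted alkene (H2, RhCl(PPh3)3, benzene) to 15.

**Step 9 (one-flask amidation/allylation).** Risks are incomplete amidation, a second addition, or base-induced migration of the double bond and epimerisation next to the ketone. The fallback sets out from Weinreb amide 18 (isolated after the amidation stage) and comes back at the target 21.
- Acetylate 18 (Ac2O, pyridine, DMAP) to the diacetate amide F9.
- Reduce only the amide with Cp2Zr(H)Cl (THF, 23 °C) to the aldehyde F10.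
- Add the allyl unit without base by the Me2AlCl-promoted carbonyl-ene reaction with 2,3-dimethylbut-1-ene 17 (CH2Cl2, −78 °C, hydrogen taken from the methyl group), giving the homoallylic alcohol F11 as both carbinol epimers.
- Oxidise with Dess–Martin periodinane/NaHCO3 to 21.

Further compounds
F1 | step 6 | methyl (2E)-3-(hydroxymethyl)-5-[(2R,3R)-3-methyl-3-{2-[(2-nitrophenyl)selanyl]ethyl}oxiran-2-yl]pent-2-enoate | COC(=O)/C=C(\CC[C@H]1O[C@]1(C)CC[Se]c1ccccc1[N+](=O)[O-])CO
F2 | step 6 | methyl (2E)-5-[(2R,3R)-3-ethenyl-3-methyloxiran-2-yl]-3-(hydroxymethyl)pent-2-enoate | COC(=O)/C=C(\CC[C@H]1O[C@]1(C)C=C)CO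
F3 | step 6 | methyl (2E)-2-[(6R,7S)-7-ethenyl-6-hydroxy-7-methyloxepan-3-ylidene]acetate | C=C[C@]1(C)OC/C(=C/C(=O)OC)CC[C@H]1O
F4 | step 6 | methyl (2E)-2-[(6R,7S)-7-ethenyl-7-methyl-6-(trimethylsilyloxy)oxepan-3-ylidene]acetate | C=C[C@]1(C)OC/C(=C/C(=O)OC)CC[C@H]1O[Si](C)(C)C
F5 | step 6 | methyl (2E)-2-[(6R,7S)-7-[2-(9-borabicyclo[3.3.1]nonan-9-yl)ethyl]-7-methyl-6-(trimethylsilyloxy)oxepan-3-ylidene]acetate | C1CCC2CCCC1B2CC[C@]1(C)OC/C(=C/C(=O)OC)CC[C@H]1O[Si](C)(C)C
F6 | step 8 | (2E)-2-[(6R,7S)-7-methyl-7-{2-[(2-nitrophenyl)selanyl]ethyl}-6-(trimethylsilyloxy)oxepan-3-ylidene]ethan-1-ol | [O-][N+](=O)c1ccccc1[Se]CC[C@]1(C)OC/C(=C/CO)CC[C@H]1O[Si](C)(C)C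
F7 | step 8 | (2E)-2-[(6R,7S)-7-ethenyl-7-methyl-6-(trimethylsilyloxy)oxepan-3-ylidene]ethan-1-ol | C=C[C@]1(C)OC/C(=C/CO)CC[C@H]1O[Si](C)(C)C
F8 | step 8 | methyl (2R,4E)-5-[(2S,3R,6E)-6-(2-hydroxyethylidene)-2-methyl-3-(trimethylsilyloxy)oxepan-2-yl]-2-methylpent-4-enoate | COC(=O)[C@H](C)C/C=C/[C@]1(C)OC/C(=C/CO)CC[C@H]1O[Si](C)(C)C
F9 | step 9 | (2E)-2-[(6R,7S)-6-acetoxy-7-{(4R)-5-[methoxy(methyl)amino]-4-methyl-5-oxopentyl}-7-methyloxepan-3-ylidene]ethyl acetate | CON(C)C(=O)[C@H](C)CCC[C@]1(C)OC/C(=C/COC(C)=O)CC[C@H]1OC(C)=O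
F10 | step 9 | (2E)-2-[(6R,7S)-6-acetoxy-7-methyl-7-[(4R)-4-methyl-5-oxopentyl]oxepan-3-ylidene]ethyl acetate | O=C[C@H](C)CCC[C@]1(C)OC/C(=C/COC(C)=O)CC[C@H]1OC(C)=O
F11 | step 9 | (2E)-2-[(6R,7S)-6-acetoxy-7-[(4R)-5-hydroxy-4,8-dimethyl-7-methylidenenonyl]-7-methyloxepan-3-ylidene]ethyl acetate | C=C(CC(O)[C@H](C)CCC[C@]1(C)OC/C(=C/COC(C)=O)CC[C@H]1OC(C)=O)C(C)C
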